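**Plan**

1. The C6 carbinol and the C9 ketone sit 1,4 to each other on either side of the C7=C8 alkene in the seven-membered ring. This is the pattern left when the endoperoxide of a C6=C7–C8=C9 ring diene is opened by base, so after the phenol silyl group the C6–O and C9–O bonds are cut together, back to O2 and that diene.
2. Further cuts: the C4–O acyl bond; the diene back to a C6 enol triflate and C6 ketone; C8=C9 (ring-closing metathesis); C6–C7 (methallylation); C1–C10 (anionic oxy-Cope); C6–allyl (allylboration); the cyclopentene C5=C1 (aldol) back to the cyclohexene of (S)-terpinen-4-ol.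
3. Forward: the five-membered ring comes first by ozonolysis/aldol ring contraction, then the C1 quaternary centre, then the seven-membered ring by metathesis, then diene, ester and oxygenation.
4. Stereochemistry: C4 comes from the chiral pool; C1 by 1,3-chirality transfer from a reagent-controlled C6 carbinol; C5 by thermodynamic epimerisation of a formyl group (giving the trans ring fusion); C6 by approach of singlet oxygen anti to the C1 methyl and the C4 ester.

Key step: step 15

Remark on numbering: daucane numbering is used. C1 is the methyl-bearing ring-fusion carbon, C2 and C3 the five-ring CH2 groups, C4 the carbon bearing oxygen and isopropyl, C5 the ring-fusion CH, and C6–C10 the remaining seven-ring carbons, with the second methyl on C8.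

Assumption: (S)-terpinen-4-ol is used in high enantiomeric purity; the absolute configuration of the whole series rests on it. Compound 7 is the commercial reagent solution.

**Step 1**
Reactants: 1 (S)-terpinen-4-ol
Product: 2 (S)-terpinen-4-yl triethylsilyl ether
Conditions: Et3SiOTf, 2,6-lutidine, CH2Cl2, 0 °C → rt
Reagents that add atoms: triethylsilyl trifluoromethanesulfonate, CC[Si](CC)(CC)OS(=O)(=O)C(F)(F)F
Why: Silylation of the tertiary alcohol with a silyl triflate and a hindered pyridine base masks the hydroxyl, which would otherwise compete as a leaving group in the condensation of step 3; C4 is untouched.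

**Step 2**
Reactants: 2 (S)-terpinen-4-yl triethylsilyl ether
Product: 4 (3S)-6-oxo-3-(propan-2-yl)-3-(triethylsilyloxy)heptanal, via secondary ozonide 3 (not isolated)
Conditions: O3, CH2Cl2, −78 °C; Me2S, −78 °C → rt
Reagents that add atoms: ozone, [O-][O+]=O
Why: Ozonolysis with reductive work-up cleaves the only alkene into a methyl ketone and an aldehyde and creates no stereocentre.

**Step 3**
Reactants: 4 (3S)-6-oxo-3-(propan-2-yl)-3-(triethylsilyloxy)heptanal
Product: 6 (5R)-2-methyl-5-(propan-2-yl)-5-(triethylsilyloxy)cyclopent-1-ene-1-carbaldehyde, via aldol adduct 5 (not isolated)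
Conditions: Bn2NH·CF3CO2H (0.3 equiv), toluene, 50 °C
Reagents that add atoms: none
Why: Amine-catalysed intramolecular aldol condensation (5-enolexo): the secondary ammonium salt condenses only with the aldehyde, the enamine adds to the methyl ketone and water is lost into conjugation, the usual ring contraction of keto aldehydes from 1-methylcyclohexenes.

**Step 4**
Reactants: 6 (5R)-2-methyl-5-(propan-2-yl)-5-(triethylsilyloxy)cyclopent-1-ene-1-carbaldehyde; 7 (−)-B-allyldiisopinocampheylborane
Product: 9 (1S)-1-[(5R)-2-methyl-5-(propan-2-yl)-5-(triethylsilyloxy)cyclopent-1-en-1-yl]but-3-en-1-ol, via borinate ester 8 (not isolated)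
Conditions: 7 (1.3 equiv), Et2O, −78 °C → rt; NaOH, H2O2, 0 °C
Reagents that add atoms: 7 (−)-B-allyldiisopinocampheylborane, C=CCB([C@@H]1C[C@@H]2C[C@H]([C@H]1C)C2(C)C)[C@@H]1C[C@@H]2C[C@H]([C@H]1C)C2(C)C
Why: Brown allylboration through a chair Zimmerman–Traxler transition state; the (+)-α-pinene-derived reagent should add to the Si face of the conjugated aldehyde as it does with aryl aldehydes, setting C6 as S by reagent control (the antipodal borane is the remedy should the sense prove opposite).

**Step 5**
Reactants: 9 (1S)-1-[(5R)-2-methyl-5-(propan-2-yl)-5-(triethylsilyloxy)cyclopent-1-en-1-yl]but-3-en-1-ol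
Product: 10 (1R)-2-[(1S)-1-hydroxybut-3-en-1-yl]-3-methyl-1-(propan-2-yl)cyclopent-2-en-1-ol
Conditions: Bu4NF, THF, rt
Reagents that add atoms: none
Why: Fluoride desilylation frees the tertiary hydroxyl so that the enolate of step 6 has an alkoxide, which cannot be expelled, on its β-carbon.

**Step 6**
Reactants: 10 (1R)-2-[(1S)-1-hydroxybut-3-en-1-yl]-3-methyl-1-(propan-2-yl)cyclopent-2-en-1-ol
Product: 13 (1R,2R,5R)-2-hydroxy-5-methyl-2-(propan-2-yl)-5-(prop-2-en-1-yl)cyclopentane-1-carbaldehyde, via dipotassium enolate alkoxide 11 (not isolated), via C5-epimeric aldehyde 12 (not isolated)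
Conditions: KH (2.5 equiv), 18-crown-6, THF, 0 °C → rt; AcOH, −78 °C; crude, DBU (0.2 equiv), CH2Cl2, rt
Reagents that add atoms: none
Why: Anionic oxy-Cope rearrangement: in the chair transition state the ring methyl on the alkene terminus forces H-6 axial and the alkoxide equatorial, so the (6S) carbinol hands the allyl unit to the isopropyl face of C1 (1,3-chirality transfer, 1R), and amine-base equilibration of the α-branched aldehyde should then place the formyl group anti to both the isopropyl and the allyl group (5R).

**Step 7**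
Reactants: 13 (1R,2R,5R)-2-hydroxy-5-methyl-2-(propan-2-yl)-5-(prop-2-en-1-yl)cyclopentane-1-carbaldehyde; 14 3-bromo-2-methylprop-1-ene
Product: 15 (1R,2S,3R)-2-(1-hydroxy-3-methylbut-3-en-1-yl)-3-methyl-1-(propan-2-yl)-3-(prop-2-en-1-yl)cyclopentan-1-ol (either configuration at the side-chain carbinol)
Conditions: 14 (3 equiv), Zn dust, THF/sat. aq NH4Cl, 0 °C → rt
Reagents that add atoms: 14 3-bromo-2-methylprop-1-ene, CC(=C)CBr
Why: Barbier allylation with zinc in aqueous medium is mild enough for the β-hydroxy aldehyde; the new C6 carbinol centre is not controlled and is erased in step 9.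

**Step 8**
Reactants: 15 (1R,2S,3R)-2-(1-hydroxy-3-methylbut-3-en-1-yl)-3-methyl-1-(propan-2-yl)-3-(prop-2-en-1-yl)cyclopentan-1-ol
Product: 16 (1R,4R,5S)-dauc-8-ene-4,6-diol (trans ring fusion, either configuration at C6)
Conditions: second-generation Grubbs catalyst (5 mol %), CH2Cl2 (0.005 M), 40 °C
Reagents that add atoms: none
Why: Ring-closing metathesis of the allyl alkene onto the 1,1-disubstituted methallyl alkene closes the seven-membered ring as the trisubstituted C8=C9 alkene, the trans-disposed chains on C1 and C5 becoming the trans ring fusion; no stereocentre is formed.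

**Step 9**
Reactants: 16 (1R,4R,5S)-dauc-8-ene-4,6-diol
Product: 17 (1R,4R,5R)-4-hydroxydauc-8-en-6-one
Conditions: Dess–Martin periodinane, NaHCO3, CH2Cl2, 0 °C
Reagents that add atoms: none
Why: Buffered Dess–Martin oxidation converts both C6 epimers of the secondary alcohol into one β,γ-unsaturated ketone without moving the alkene or touching the tertiary alcohol.

**Step 10**
Reactants: 17 (1R,4R,5R)-4-hydroxydauc-8-en-6-one
Product: 19 (1R,4R,5R)-4-hydroxydauca-6,8-dien-6-yl trifluoromethanesulfonate, via dipotassium dienolate 18 (not isolated)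
Conditions: KN(SiMe3)2 (2.2 equiv), THF, −78 °C; PhNTf2, −78 → 0 °C; sat. aq NH4Cl
Reagents that add atoms: N-phenylbis(trifluoromethanesulfonimide), O=S(=O)(N(c1ccccc1)S(=O)(=O)C(F)(F)F)C(F)(F)F
Why: Enol triflate formation: C7–H is both α to the ketone and allylic, so deprotonation gives the linear dienolate, which is O-sulfonylated, while the second equivalent of base holds the hydroxyl as its unreactive hindered alkoxide.

**Step 11**
Reactants: 19 (1R,4R,5R)-4-hydroxydauca-6,8-dien-6-yl trifluoromethanesulfonate
Product: 20 (1R,4R,5R)-dauca-6,8-dien-4-ol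
Conditions: Pd(OAc)2 (5 mol %), PPh3 (10 mol %), Bu3N, HCO2H, DMF, 60 °C
Reagents that add atoms: none
Why: Palladium-catalysed formate reduction of an alkenyl triflate (oxidative addition to zerovalent palladium, decarboxylation of formate, reductive elimination) replaces the triflate by hydrogen and leaves the C6=C7–C8=C9 diene.

**Step 12**
Reactants: 21 4-hydroxybenzoic acid
Product: 23 4-(tert-butyldimethylsilyloxy)benzoic acid, via bis-silylated acid 22 (not isolated)
Conditions: t-BuMe2SiCl (2.2 equiv), imidazole, DMF, rt; then AcOH/THF/H2O, rt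
Reagents that add atoms: tert-butyl(chloro)dimethylsilane, CC(C)(C)[Si](C)(C)Cl
Why: Silylation of both acidic sites followed by selective hydrolysis of the far more labile silyl ester leaves only the phenol protected.

**Step 13**
Reactants: 23 4-(tert-butyldimethylsilyloxy)benzoic acid
Product: 24 4-(tert-butyldimethylsilyloxy)benzoyl chloride
Conditions: (COCl)2, DMF (cat.), CH2Cl2, 0 °C → rt
Reagents that add atoms: oxalyl chloride, ClC(=O)C(=O)Cl
Why: Acid chloride formation through the Vilsmeier-type chloroiminium intermediate proceeds under conditions the aryl silyl ether tolerates.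

**Step 14**
Reactants: 20 (1R,4R,5R)-dauca-6,8-dien-4-ol; 24 4-(tert-butyldimethylsilyloxy)benzoyl chloride
Product: 26 (1R,4R,5R)-dauca-6,8-dien-4-yl 4-(tert-butyldimethylsilyloxy)benzoate, via lithium alkoxide 25 (not isolated)
Conditions: n-BuLi (1.05 equiv), THF, −78 °C; then 24, −78 → 0 °C
Reagents that add atoms: none
Why: O-Acylation of a preformed lithium alkoxide with an aroyl chloride is the standard way to esterify a hindered tertiary alcohol, and C4 keeps its configuration because the C–O bond is not broken.

**Step 15**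
Reactants: 26 (1R,4R,5R)-dauca-6,8-dien-4-yl 4-(tert-butyldimethylsilyloxy)benzoate
Product: 28 (1R,4R,5S,6S)-6-hydroxy-9-oxodauc-7-en-4-yl 4-(tert-butyldimethylsilyloxy)benzoate, via endoperoxide 27 (not isolated)
Conditions: O2, tetraphenylporphyrin (1 mol %), visible light, CH2Cl2, 0 °C; then Et3N (0.5 equiv), 0 °C → rt
Reagents that add atoms: dioxygen, O=O
Why: Porphyrin-sensitised singlet oxygen adds across C6 and C9 of the cisoid ring diene in a concerted suprafacial [4+2] cycloaddition, and triethylamine then removes H-9 while the O–O bond breaks (Kornblum–DeLaMare rearrangement), which leaves the C9 ketone, the C7=C8 alkene and, after protonation, the C6 alcohol. The closest known reaction type is the photooxygenation of cyclohepta-1,3-dienes followed by amine isomerisation of the endoperoxide to a 4-hydroxycyclohept-2-enone. The only ring closed is the transient peroxide bridge of 27, formed with both C–O bonds at once by the cycloaddition and opened again in the same flask, so no new ring remains. The one new stereocentre, C6 (S), is set by the face of oxygen approach: the C1 methyl and the C4 aroyloxy group both lie on the face opposite H-5 and crowd the two diene termini there, so oxygen should enter on the H-5 face. The step also needs proton removal at C9 and not at C6, which is secured because H-9 sits next to a CH2 group whereas H-6 is buried beside C5 between two fully substituted carbons. The electron-rich cisoid diene should react by cycloaddition faster than by the ene pathway, and the aryl ester and silyl ether are inert to these neutral conditions.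

**Step 16**
Reactants: 28 (1R,4R,5S,6S)-6-hydroxy-9-oxodauc-7-en-4-yl 4-(tert-butyldimethylsilyloxy)benzoate
Product: 29 (1R,4R,5S,6S)-6-hydroxy-9-oxodauc-7-en-4-yl 4-hydroxybenzoate (target)
Conditions: Bu4NF, AcOH, THF, 0 °C
Reagents that add atoms: none
Why: Fluoride cleavage of the aryl silyl ether, buffered with acetic acid so that neither the 4-hydroxy-enone nor the ester meets free base; no stereocentre is affected.

**Compound list**

1 | (S)-terpinen-4-ol, (1S)-4-methyl-1-(propan-2-yl)cyclohex-3-en-1-ol | CC1=CC[C@](O)(C(C)C)CC1 | starting material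
2 | (S)-terpinen-4-yl triethylsilyl ether | CC1=CC[C@](O[Si](CC)(CC)CC)(C(C)C)CC1 | intermediate
3 | secondary ozonide (1,2,4-trioxolane) of 2, not isolated | CC12CC[C@@](O[Si](CC)(CC)CC)(C(C)C)CC(OO1)O2 | intermediate
4 | (3S)-6-oxo-3-(propan-2-yl)-3-(triethylsilyloxy)heptanal | CC(=O)CC[C@@](O[Si](CC)(CC)CC)(C(C)C)CC=O | intermediate
5 | aldol adduct, (5R)-2-hydroxy-2-methyl-5-(propan-2-yl)-5-(triethylsilyloxy)cyclopentane-1-carbaldehyde, not isolated | O=CC1C(C)(O)CC[C@@]1(O[Si](CC)(CC)CC)C(C)C | intermediate
6 | (5R)-2-methyl-5-(propan-2-yl)-5-(triethylsilyloxy)cyclopent-1-ene-1-carbaldehyde | O=CC1=C(C)CC[C@@]1(O[Si](CC)(CC)CC)C(C)C | intermediate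
7 | (−)-B-allyldiisopinocampheylborane, from (+)-α-pinene | C=CCB([C@@H]1C[C@@H]2C[C@H]([C@H]1C)C2(C)C)[C@@H]1C[C@@H]2C[C@H]([C@H]1C)C2(C)C | starting material
8 | diisopinocampheylborinate ester of 9, not isolated | C=CC[C@H](OB([C@@H]2C[C@@H]3C[C@H]([C@H]2C)C3(C)C)[C@@H]2C[C@@H]3C[C@H]([C@H]2C)C3(C)C)C1=C(C)CC[C@@]1(O[Si](CC)(CC)CC)C(C)C | intermediate
9 | (1S)-1-[(5R)-2-methyl-5-(propan-2-yl)-5-(triethylsilyloxy)cyclopent-1-en-1-yl]but-3-en-1-ol | C=CC[C@H](O)C1=C(C)CC[C@@]1(O[Si](CC)(CC)CC)C(C)C | intermediate
10 | (1R)-2-[(1S)-1-hydroxybut-3-en-1-yl]-3-methyl-1-(propan-2-yl)cyclopent-2-en-1-ol | C=CC[C@H](O)C1=C(C)CC[C@@]1(O)C(C)C | intermediate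
11 | dipotassium salt of 13 (C6 enolate, C4 alkoxide), not isolated | [K+].[K+].[O-]C=C1[C@@](C)(CC=C)CC[C@@]1([O-])C(C)C | intermediate
12 | (1S,2R,5R)-2-hydroxy-5-methyl-2-(propan-2-yl)-5-(prop-2-en-1-yl)cyclopentane-1-carbaldehyde, the C5 epimer of 13 (formyl cis to isopropyl and allyl), not isolated | O=C[C@H]1[C@@](C)(CC=C)CC[C@@]1(O)C(C)C | intermediate
13 | (1R,2R,5R)-2-hydroxy-5-methyl-2-(propan-2-yl)-5-(prop-2-en-1-yl)cyclopentane-1-carbaldehyde (formyl cis to hydroxyl and methyl) | O=C[C@@H]1[C@@](C)(CC=C)CC[C@@]1(O)C(C)C | intermediate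
14 | 3-bromo-2-methylprop-1-ene | CC(=C)CBr | starting material
15 | (1R,2S,3R)-2-(1-hydroxy-3-methylbut-3-en-1-yl)-3-methyl-1-(propan-2-yl)-3-(prop-2-en-1-yl)cyclopentan-1-ol, side-chain carbinol not defined | C=CC[C@@]1(C)CC[C@@](O)(C(C)C)[C@@H]1C(O)CC(C)=C | intermediate
16 | (1R,4R,5S)-dauc-8-ene-4,6-diol, trans-fused, C6 not defined | CC1=CC[C@@]2(C)CC[C@@](O)(C(C)C)[C@@H]2C(O)C1 | intermediate
17 | (1R,4R,5R)-4-hydroxydauc-8-en-6-one, trans-fused | CC1=CC[C@@]2(C)CC[C@@](O)(C(C)C)[C@@H]2C(=O)C1 | intermediate
18 | dipotassium salt of 17 (C6 dienolate, C4 alkoxide), not isolated | CC1=CC[C@@]2(C)CC[C@@]([O-])(C(C)C)[C@@H]2C([O-])=C1.[K+].[K+] | intermediate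
19 | (1R,4R,5R)-4-hydroxydauca-6,8-dien-6-yl trifluoromethanesulfonate | CC1=CC[C@@]2(C)CC[C@@](O)(C(C)C)[C@@H]2C(OS(=O)(=O)C(F)(F)F)=C1 | intermediate
20 | (1R,4R,5R)-dauca-6,8-dien-4-ol, trans-fused | CC1=CC[C@@]2(C)CC[C@@](O)(C(C)C)[C@@H]2C=C1 | intermediate
21 | 4-hydroxybenzoic acid | OC(=O)c1ccc(O)cc1 | starting material
22 | tert-butyldimethylsilyl 4-(tert-butyldimethylsilyloxy)benzoate, not isolated | CC(C)(C)[Si](C)(C)OC(=O)c1ccc(O[Si](C)(C)C(C)(C)C)cc1 | intermediate
23 | 4-(tert-butyldimethylsilyloxy)benzoic acid | OC(=O)c1ccc(O[Si](C)(C)C(C)(C)C)cc1 | intermediate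
24 | 4-(tert-butyldimethylsilyloxy)benzoyl chloride | ClC(=O)c1ccc(O[Si](C)(C)C(C)(C)C)cc1 | intermediate
25 | lithium (1R,4R,5R)-dauca-6,8-dien-4-olate, not isolated | CC1=CC[C@@]2(C)CC[C@@]([O-])(C(C)C)[C@@H]2C=C1.[Li+] | intermediate
26 | (1R,4R,5R)-dauca-6,8-dien-4-yl 4-(tert-butyldimethylsilyloxy)benzoate, trans-fused | CC1=CC[C@@]2(C)CC[C@@](OC(=O)c3ccc(O[Si](C)(C)C(C)(C)C)cc3)(C(C)C)[C@@H]2C=C1 | intermediate
27 | (1R,4R,5S,6S,9S)-6,9-epidioxydauc-7-en-4-yl 4-(tert-butyldimethylsilyloxy)benzoate (peroxide bridge on the H-5 face), not isolated | CC1=C[C@@H]2OO[C@H]1C[C@@]3(C)CC[C@@](OC(=O)c4ccc(O[Si](C)(C)C(C)(C)C)cc4)(C(C)C)[C@H]23 | intermediate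
28 | (1R,4R,5S,6S)-6-hydroxy-9-oxodauc-7-en-4-yl 4-(tert-butyldimethylsilyloxy)benzoate | CC1=C[C@H](O)[C@@H]2[C@](C)(CC[C@@]2(OC(=O)c2ccc(O[Si](C)(C)C(C)(C)C)cc2)C(C)C)CC1=O | intermediate
29 | (1R,4R,5S,6S)-6-hydroxy-9-oxodauc-7-en-4-yl 4-hydroxybenzoate | CC1=C[C@H](O)[C@@H]2[C@](C)(CC[C@@]2(OC(=O)c2ccc(O)cc2)C(C)C)CC1=O | target

**Step count and risks**

Total: 16 steps. Longest linear sequence: 14 steps (steps 1–11 and 14–16); steps 12 and 13 are a two-step side branch.

Most likely to fail:

1. Step 3. The aldehyde-derived enamine may expel the β-silyloxy group before it closes the ring, or the ketone side may enolise and close to the isomeric acetylcyclopentene. Fallback: setting out from 4, ring closure and dehydration are separated. Pyrrolidine/AcOH in CH2Cl2 at 0 °C is stopped at the aldol adduct 5, which is isolated. Its only free hydroxyl, the new tertiary one on the methyl-bearing carbon, is then removed with the Burgess reagent (toluene, 50 °C). This is a syn-elimination through a sulfamate ester that takes the acidic hydrogen next to the formyl group and needs neither enamine nor enolate, and it returns to 6.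

2. Step 6. The hindered potassium alkoxide may fragment by loss of the allyl unit instead of rearranging onto the tetrasubstituted alkene, and the β-hydroxy aldehyde may open by retro-aldol cleavage or dehydrate while C5 is equilibrated. Fallback: setting out from 6 with the silyl ether kept, allylMgBr and CuBr·SMe2 in the presence of Me3SiCl (THF, −78 °C) should add the allyl group 1,4 and trap the enolate as the trimethylsilyl enol ether F1. Mild aqueous acid gives the silyl-protected aldehyde F2, and Bu4NF (THF, rt) then removes the triethylsilyl group and, being basic, equilibrates C5, returning to 13. The face of C1 is then chosen by the ring and not by a reagent (approach anti to the pseudo-axial silyloxy group is expected), so C1 epimers may have to be separated.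

3. Step 15. The amine may remove H-6 instead of H-9 or isomerise the hydroxy-enone further to the 1,4-dione, and an ene reaction at the C8 methyl may compete with cycloaddition. Fallback: setting out from endoperoxide 27, made as in step 15 but without amine, the O–O bond is reduced with Zn in AcOH to the cis-6,9-diol F3. The C9 carbinol, allylic and far less hindered than the C6 carbinol, is then oxidised selectively with MnO2 (CH2Cl2, rt), returning to 28. The two C–O bonds are still formed by the same cycloaddition.

**Further compounds**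

F0 | step 3 | none | none
F1 | step 6 | trimethylsilyl enol ether of the conjugate allylation product, C4 triethylsilyl ether | C[Si](C)(C)OC=C1[C@@](C)(CC=C)CC[C@@]1(O[Si](CC)(CC)CC)C(C)C
F2 | step 6 | (2R,5R)-5-methyl-2-(propan-2-yl)-5-(prop-2-en-1-yl)-2-(triethylsilyloxy)cyclopentane-1-carbaldehyde, C1 of the ring (daucane C5) not defined | O=CC1[C@@](C)(CC=C)CC[C@@]1(O[Si](CC)(CC)CC)C(C)C
F3 | step 15 | (1R,4R,5S,6S,9S)-6,9-dihydroxydauc-7-en-4-yl 4-(tert-butyldimethylsilyloxy)benzoate, both hydroxyls on the H-5 face | CC1=C[C@H](O)[C@@H]2[C@](C)(CC[C@@]2(OC(=O)c2ccc(O[Si](C)(C)C(C)(C)C)cc2)C(C)C)C[C@@H]1O
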